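**Strategy.** Everything rests on dissolving the dihydrofuran of ring A (O1, C2, C3, C3a, C7a of the benzofuran that carries the styryl arm) into three pieces. O1–C7a–C3a–C3 is an o-quinone methide in disguise, because C3 is a diarylmethine ortho to a phenolic oxygen, and C2, benzylic to a 4-oxygenated aryl group, is a sulfonium benzylide carbon. In one flask the aryllithium of the finished ring B unit (the second dihydrobenzofuran) adds to an O-Boc salicylaldehyde, Boc transfer unveils the o-quinone methide, and an isothiocineole-derived ylide closes ring A by formal [4+1] annulation, setting C2 and C3 trans. Ring B is made the same way; the stilbene is attached afterwards.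

Key step: step 6

Remarks (one line each):
- Naming: ring A is the 2,3-dihydro-1-benzofuran that carries the styryl group, ring B the other one; locants are those of 1-benzofuran.
- Materials: the two bromo(hydroxy)methoxybenzaldehydes, 3,5-dimethoxyphenylmagnesium chloride solution, both antipodes of isothiocineole and 4-acetoxystyrene are taken as catalogue items.
- Stereochemistry: the isothiocineole antipodes 4 and 12 are the ones whose benzylides give the (2R,3R) ring in step 3 and the (2S,3S) ring in step 6, respectively.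

**Step 1**
Reactants: 1 4-bromo-2-hydroxy-6-methoxybenzaldehyde
Product: 2 5-bromo-2-formyl-3-methoxyphenyl tert-butyl carbonate
Conditions: Boc2O, DMAP (cat.), i-Pr2NEt, THF, 0 °C → rt
Reagents that add atoms: di-tert-butyl dicarbonate, CC(C)(C)OC(=O)OC(=O)OC(C)(C)C
Why: DMAP-catalysed O-acylation of the phenol (carbonate formation) installs the Boc group that later acts as the internal leaving group for o-quinone methide formation.

**Step 2**
Reactants: 3 4-methoxybenzyl chloride; 4 isothiocineole (the enantiomer chosen to give 9)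
Product: 5 6-(4-methoxybenzyl)-4,7,7-trimethyl-6-thiabicyclo[3.2.1]octan-6-ium tetrafluoroborate
Conditions: NaBF4, CH2Cl2/H2O, rt
Reagents that add atoms: sodium tetrafluoroborate, [Na+].F[B-](F)(F)F
Why: S-alkylation of the bicyclic sulfide (sulfonium salt formation) should take place on the less hindered sulfur lone pair, and anion exchange gives a single non-nucleophilic sulfonium salt.

**Step 3**
Reactants: 2 5-bromo-2-formyl-3-methoxyphenyl tert-butyl carbonate; 6 3,5-dimethoxyphenylmagnesium chloride; 5 sulfonium tetrafluoroborate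
Product: 9 (2R,3R)-6-bromo-3-(3,5-dimethoxyphenyl)-4-methoxy-2-(4-methoxyphenyl)-2,3-dihydro-1-benzofuran, via sulfonium ylide 7 (not isolated), via o-quinone methide 8 (not isolated)
Conditions: 2, THF, −78 °C, add 6 (1.0 equiv); then 7 (from 5, LiN(SiMe3)2, THF, −78 °C) by cannula; −78 → 0 °C; aq NH4Cl
Reagents that add atoms: none
Why: Proposed new method: the Grignard reagent adds to the aldehyde, the magnesium alkoxide takes over the neighbouring Boc group and expels tert-butyl carbonate to give o-quinone methide 8, ylide 7 adds to its exocyclic carbon and the phenoxide displaces the sulfide at the benzylic carbon (5-exo-tet, inversion), the face-shielded chiral ylide being expected to set C2 and, through an anti open transition state, C3 as the trans (2R,3R) pair; the closest known reaction types are the Boc-transfer generation of o-quinone methides from O-Boc salicylaldehydes with organometallic reagents and the formal [4+1] annulation of o-quinone methides with sulfonium ylides.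

**Step 4**
Reactants: 10 2-bromo-6-hydroxy-4-methoxybenzaldehyde
Product: 11 3-bromo-2-formyl-5-methoxyphenyl tert-butyl carbonate
Conditions: Boc2O, DMAP (cat.), i-Pr2NEt, THF, 0 °C → rt
Reagents that add atoms: di-tert-butyl dicarbonate, CC(C)(C)OC(=O)OC(=O)OC(C)(C)C
Why: DMAP-catalysed carbonate formation on the phenol, as in step 1; the aryl bromide is the later handle for the stilbene.

**Step 5**
Reactants: 3 4-methoxybenzyl chloride; 12 isothiocineole (the enantiomer chosen to give 17)
Product: 13 6-(4-methoxybenzyl)-4,7,7-trimethyl-6-thiabicyclo[3.2.1]octan-6-ium tetrafluoroborate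
Conditions: NaBF4, CH2Cl2/H2O, rt
Reagents that add atoms: sodium tetrafluoroborate, [Na+].F[B-](F)(F)F
Why: Sulfonium salt formation as in step 2, here with the antipodal sulfide to give the mirror-image salt needed for ring A.

**Step 6**
Reactants: 9 ring B bromide; 11 3-bromo-2-formyl-5-methoxyphenyl tert-butyl carbonate; 13 antipodal sulfonium tetrafluoroborate
Product: 17 (2S,3S)-4-bromo-3-[(2R,3R)-3-(3,5-dimethoxyphenyl)-4-methoxy-2-(4-methoxyphenyl)-2,3-dihydro-1-benzofuran-6-yl]-6-methoxy-2-(4-methoxyphenyl)-2,3-dihydro-1-benzofuran, via aryllithium 14 (not isolated), via sulfonium ylide 15 (not isolated), via o-quinone methide 16 (not isolated)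
Conditions: 9, t-BuLi (2.0 equiv), THF, −78 °C; 11, −78 °C; MgBr2·OEt2; then 15 (from 13, LiN(SiMe3)2, THF, −78 °C) by cannula; −78 → 0 °C; aq NH4Cl
Reagents that add atoms: none
Why: Proposed new method: aryllithium 14 adds to the formyl group of 11, the alkoxide takes over the neighbouring Boc group and, with magnesium bromide present, tert-butyl carbonate is expelled to give o-quinone methide 16; ylide 15 adds to its exocyclic carbon (the future C3) and the liberated phenoxide displaces the sulfide at the benzylic carbon (the future C2), so that the union of the two halves and the closure of ring A take place in one flask. The closest known reaction types are the Boc-transfer generation of o-quinone methides from O-Boc salicylaldehydes with organometallic reagents and the formal [4+1] annulation of o-quinone methides with sulfonium ylides; new are their merger and the use of a chiral semi-stabilised benzylide for absolute control. Ring A is closed by a 5-exo-tet SN2 displacement (O1 onto C2, inversion at C2) that follows the intermolecular C2–C3 bond formation. C2 is controlled by the sulfide, which exposes one face of the ylide carbon, and C3 is set in the same addition, an anti open transition state keeping the two aryl groups apart so that the invertive closure should give the 2,3-trans (2S,3S) pair; the stereocentres of ring B are too remote to interfere, so the control is by reagent. The step needs chemoselective attack of 14 on the formyl group (fast at −78 °C, carbonate and aryl bromide untouched) and capture of 16 before it self-condenses, which is secured by releasing 16 only when 15 is already in the flask.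

**Step 7**
Reactants: 17 ring A/ring B hexamethyl ether bromide
Product: 19 (2S,3S)-2-(4-acetoxyphenyl)-3-[(2R,3R)-4-acetoxy-2-(4-acetoxyphenyl)-3-(3,5-diacetoxyphenyl)-2,3-dihydro-1-benzofuran-6-yl]-4-bromo-2,3-dihydro-1-benzofuran-6-yl acetate, via hexaphenol 18 (not isolated)
Conditions: BBr3 (excess), CH2Cl2, −78 °C → rt; MeOH quench, concentrate; then Ac2O, pyridine, DMAP (cat.), rt
Reagents that add atoms: acetic anhydride, CC(=O)OC(C)=O
Why: Lewis acid cleavage of the six aryl methyl ethers (BBr3 demethylation) is placed before the stilbene exists, so no acid-induced cyclisation onto a styrene is possible; the thermodynamically preferred trans rings should persist, and acetylation turns the air-sensitive hexaphenol into a stable hexaacetate.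

**Step 8**
Reactants: 19 hexaacetate bromide; 20 4-acetoxystyrene
Product: 22 (2S,3S)-3-[(2R,3R)-3-(3,5-dihydroxyphenyl)-4-hydroxy-2-(4-hydroxyphenyl)-2,3-dihydro-1-benzofuran-6-yl]-2-(4-hydroxyphenyl)-4-[(E)-2-(4-hydroxyphenyl)ethenyl]-2,3-dihydro-1-benzofuran-6-ol, via heptaacetate 21 (not isolated)
Conditions: Pd(OAc)2 (10 mol%), P(o-tol)3, Et3N, DMF, 100 °C, argon; then K2CO3, MeOH, 0 °C → rt
Reagents that add atoms: none
Why: Mizoroki–Heck reaction (oxidative addition of the aryl bromide to zerovalent palladium, syn insertion and syn β-hydride elimination) should give the E-stilbene, and carbonate-mediated methanolysis then removes all seven acetates without acid, leaving the four stereocentres untouched.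

**Compound list**

1 | 4-bromo-2-hydroxy-6-methoxybenzaldehyde | O=Cc1c(O)cc(Br)cc1OC | starting material
2 | 5-bromo-2-formyl-3-methoxyphenyl tert-butyl carbonate | O=Cc1c(OC(=O)OC(C)(C)C)cc(Br)cc1OC | intermediate
3 | 4-methoxybenzyl chloride | COc1ccc(CCl)cc1 | starting material
4 | 4,7,7-trimethyl-6-thiabicyclo[3.2.1]octane (isothiocineole, one enantiomer; 4, 5, 7, 12, 13 and 15 are drawn without their configuration) | CC1CCC2CC1SC2(C)C | starting material
5 | 6-(4-methoxybenzyl)-4,7,7-trimethyl-6-thiabicyclo[3.2.1]octan-6-ium tetrafluoroborate (from 4; benzyl group on the sulfur face next to the one-carbon bridge) | CC1CCC2CC1[S+](Cc1ccc(OC)cc1)C2(C)C.F[B-](F)(F)F | intermediate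
6 | 3,5-dimethoxyphenylmagnesium chloride (THF solution) | COc1cc([Mg]Cl)cc(OC)c1 | starting material
7 | sulfonium ylide from 5 | CC1CCC2CC1[S+]([CH-]c1ccc(OC)cc1)C2(C)C | intermediate
8 | 3-bromo-6-[(3,5-dimethoxyphenyl)methylidene]-5-methoxycyclohexa-2,4-dien-1-one (exocyclic geometry not defined) | O=C1C=C(Br)C=C(OC)C1=Cc1cc(OC)cc(OC)c1 | intermediate
9 | (2R,3R)-6-bromo-3-(3,5-dimethoxyphenyl)-4-methoxy-2-(4-methoxyphenyl)-2,3-dihydro-1-benzofuran | Brc1cc(OC)c2c(c1)O[C@@H](c1ccc(OC)cc1)[C@@H]2c1cc(OC)cc(OC)c1 | intermediate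
10 | 2-bromo-6-hydroxy-4-methoxybenzaldehyde | O=Cc1c(O)cc(OC)cc1Br | starting material
11 | 3-bromo-2-formyl-5-methoxyphenyl tert-butyl carbonate | O=Cc1c(OC(=O)OC(C)(C)C)cc(OC)cc1Br | intermediate
12 | 4,7,7-trimethyl-6-thiabicyclo[3.2.1]octane (isothiocineole, mirror image of 4) | CC1CCC2CC1SC2(C)C | starting material
13 | 6-(4-methoxybenzyl)-4,7,7-trimethyl-6-thiabicyclo[3.2.1]octan-6-ium tetrafluoroborate (mirror image of 5) | CC1CCC2CC1[S+](Cc1ccc(OC)cc1)C2(C)C.F[B-](F)(F)F | intermediate
14 | [(2R,3R)-3-(3,5-dimethoxyphenyl)-4-methoxy-2-(4-methoxyphenyl)-2,3-dihydro-1-benzofuran-6-yl]lithium | [Li]c1cc(OC)c2c(c1)O[C@@H](c1ccc(OC)cc1)[C@@H]2c1cc(OC)cc(OC)c1 | intermediate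
15 | sulfonium ylide from 13 (mirror image of 7) | CC1CCC2CC1[S+]([CH-]c1ccc(OC)cc1)C2(C)C | intermediate
16 | 5-bromo-6-[[(2R,3R)-3-(3,5-dimethoxyphenyl)-4-methoxy-2-(4-methoxyphenyl)-2,3-dihydro-1-benzofuran-6-yl]methylidene]-3-methoxycyclohexa-2,4-dien-1-one (exocyclic geometry not defined) | O=C1C=C(OC)C=C(Br)C1=Cc1cc(OC)c2c(c1)O[C@@H](c1ccc(OC)cc1)[C@@H]2c1cc(OC)cc(OC)c1 | intermediate
17 | (2S,3S)-4-bromo-3-[(2R,3R)-3-(3,5-dimethoxyphenyl)-4-methoxy-2-(4-methoxyphenyl)-2,3-dihydro-1-benzofuran-6-yl]-6-methoxy-2-(4-methoxyphenyl)-2,3-dihydro-1-benzofuran | Brc1cc(OC)cc2c1[C@H](c1cc(OC)c3c(c1)O[C@@H](c1ccc(OC)cc1)[C@@H]3c1cc(OC)cc(OC)c1)[C@@H](c1ccc(OC)cc1)O2 | intermediate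
18 | (2S,3S)-4-bromo-3-[(2R,3R)-3-(3,5-dihydroxyphenyl)-4-hydroxy-2-(4-hydroxyphenyl)-2,3-dihydro-1-benzofuran-6-yl]-2-(4-hydroxyphenyl)-2,3-dihydro-1-benzofuran-6-ol | Brc1cc(O)cc2c1[C@H](c1cc(O)c3c(c1)O[C@@H](c1ccc(O)cc1)[C@@H]3c1cc(O)cc(O)c1)[C@@H](c1ccc(O)cc1)O2 | intermediate
19 | (2S,3S)-2-(4-acetoxyphenyl)-3-[(2R,3R)-4-acetoxy-2-(4-acetoxyphenyl)-3-(3,5-diacetoxyphenyl)-2,3-dihydro-1-benzofuran-6-yl]-4-bromo-2,3-dihydro-1-benzofuran-6-yl acetate | Brc1cc(OC(C)=O)cc2c1[C@H](c1cc(OC(C)=O)c3c(c1)O[C@@H](c1ccc(OC(C)=O)cc1)[C@@H]3c1cc(OC(C)=O)cc(OC(C)=O)c1)[C@@H](c1ccc(OC(C)=O)cc1)O2 | intermediate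
20 | 4-acetoxystyrene | CC(=O)Oc1ccc(C=C)cc1 | starting material
21 | (2S,3S)-2-(4-acetoxyphenyl)-3-[(2R,3R)-4-acetoxy-2-(4-acetoxyphenyl)-3-(3,5-diacetoxyphenyl)-2,3-dihydro-1-benzofuran-6-yl]-4-[(E)-2-(4-acetoxyphenyl)ethenyl]-2,3-dihydro-1-benzofuran-6-yl acetate | CC(=O)Oc1ccc(/C=C/c2cc(OC(C)=O)cc3c2[C@H](c2cc(OC(C)=O)c4c(c2)O[C@@H](c2ccc(OC(C)=O)cc2)[C@@H]4c2cc(OC(C)=O)cc(OC(C)=O)c2)[C@@H](c2ccc(OC(C)=O)cc2)O3)cc1 | intermediate
22 | (2S,3S)-3-[(2R,3R)-3-(3,5-dihydroxyphenyl)-4-hydroxy-2-(4-hydroxyphenyl)-2,3-dihydro-1-benzofuran-6-yl]-2-(4-hydroxyphenyl)-4-[(E)-2-(4-hydroxyphenyl)ethenyl]-2,3-dihydro-1-benzofuran-6-ol (CNP0188679.4) | Oc1ccc(/C=C/c2cc(O)cc3c2[C@H](c2cc(O)c4c(c2)O[C@@H](c2ccc(O)cc2)[C@@H]4c2cc(O)cc(O)c2)[C@@H](c2ccc(O)cc2)O3)cc1 | target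

**Step count and risks**

Total step count: 8. Longest linear sequence: 5 steps (steps 1, 3, 6, 7, 8).

Steps most likely to fail:

1. Step 6. The two aryl groups may not sort cleanly in the carbon–carbon bond-forming ylide addition (poor simple diastereoselection, seen as erosion of configuration at C3), and self-condensation of the o-quinone methide may outrun its capture. The fallback replaces the annulation by the known enantioselective intramolecular C–H insertion of a donor/donor rhodium carbene; it sets out from 9 and 10 and comes back at 17. Phenol 10 is O-alkylated with 3 (K2CO3, DMF) to 2-bromo-4-methoxy-6-[(4-methoxybenzyl)oxy]benzaldehyde F1. Aryllithium 14 (from 9, t-BuLi, THF, −78 °C) adds to it to give the diarylmethanol F2 (carbinol epimers), and Dess–Martin periodinane gives the diaryl ketone F3. Hydrazine hydrate (AcOH, n-BuOH, 120 °C) gives the hydrazone F4, and MnO2 (CH2Cl2, 0 °C) gives the diaryldiazomethane F5. With dirhodium tetrakis[(S)-N-phthaloyl-(1-adamantyl)glycinate], Rh2(S-PTAD)4 (or its antipode, whichever delivers 3S), the carbene inserts into the benzylic O–CH2 bond and closes ring A as the 2,3-cis dihydrobenzofuran F6. BF3·OEt2 (CH2Cl2, 0 °C) then epimerises C2 through the 4-methoxybenzylic cation to the trans isomer 17.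

2. Step 3. The same cascade on the 2,6-dioxygenated o-quinone methide may suffer from insufficient facial discrimination or from premature loss of the Boc group before the ylide is present. The fallback uses the same known carbene chemistry; it sets out from 1 and 6 and comes back at 9. Phenol 1 is O-alkylated with 3 (K2CO3, DMF) to 4-bromo-2-methoxy-6-[(4-methoxybenzyl)oxy]benzaldehyde F7. Grignard reagent 6 (THF, 0 °C) gives the diarylmethanol F8, and Dess–Martin periodinane gives the diaryl ketone F9. Hydrazine hydrate (AcOH, n-BuOH, 120 °C) gives the hydrazone F10, and MnO2 gives the diaryldiazomethane F11. Rh2(R-PTAD)4 (the antipodal catalyst) closes ring B by C–H insertion into the benzylic O–CH2 bond as the 2,3-cis dihydrobenzofuran F12, and BF3·OEt2 epimerises C2 to the trans isomer 9.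

3. Step 8. Oxidative addition and olefin insertion at the C4 bromide, which is flanked by the C3 diarylmethine, may be slow enough for protodebromination to compete. The fallback reverses the roles of the coupling partners; it sets out from 19 and comes back at 21. Stille coupling of 19 with Bu3SnCH=CH2 (Pd(PPh3)4, toluene, 100 °C) gives the 4-ethenyl hexaacetate F13. Its Mizoroki–Heck reaction with 4-iodophenyl acetate (Pd(OAc)2, Et3N, DMF, 80 °C) takes place at an unhindered aryl iodide and gives heptaacetate 21, which is methanolysed as in step 8.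

**Further compounds**

F1 | step 6 | 2-bromo-4-methoxy-6-[(4-methoxybenzyl)oxy]benzaldehyde | O=Cc1c(OCc2ccc(OC)cc2)cc(OC)cc1Br
F2 | step 6 | [2-bromo-4-methoxy-6-[(4-methoxybenzyl)oxy]phenyl][(2R,3R)-3-(3,5-dimethoxyphenyl)-4-methoxy-2-(4-methoxyphenyl)-2,3-dihydro-1-benzofuran-6-yl]methanol (carbinol epimers) | OC(c1c(OCc2ccc(OC)cc2)cc(OC)cc1Br)c1cc(OC)c2c(c1)O[C@@H](c1ccc(OC)cc1)[C@@H]2c1cc(OC)cc(OC)c1
F3 | step 6 | [2-bromo-4-methoxy-6-[(4-methoxybenzyl)oxy]phenyl][(2R,3R)-3-(3,5-dimethoxyphenyl)-4-methoxy-2-(4-methoxyphenyl)-2,3-dihydro-1-benzofuran-6-yl]methanone | O=C(c1c(OCc2ccc(OC)cc2)cc(OC)cc1Br)c1cc(OC)c2c(c1)O[C@@H](c1ccc(OC)cc1)[C@@H]2c1cc(OC)cc(OC)c1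
F4 | step 6 | hydrazone of F3 | NN=C(c1c(OCc2ccc(OC)cc2)cc(OC)cc1Br)c1cc(OC)c2c(c1)O[C@@H](c1ccc(OC)cc1)[C@@H]2c1cc(OC)cc(OC)c1
F5 | step 6 | diaryldiazomethane from F4 | [N-]=[N+]=C(c1c(OCc2ccc(OC)cc2)cc(OC)cc1Br)c1cc(OC)c2c(c1)O[C@@H](c1ccc(OC)cc1)[C@@H]2c1cc(OC)cc(OC)c1
F6 | step 6 | (2R,3S)-4-bromo-3-[(2R,3R)-3-(3,5-dimethoxyphenyl)-4-methoxy-2-(4-methoxyphenyl)-2,3-dihydro-1-benzofuran-6-yl]-6-methoxy-2-(4-methoxyphenyl)-2,3-dihydro-1-benzofuran (2,3-cis in ring A) | Brc1cc(OC)cc2c1[C@H](c1cc(OC)c3c(c1)O[C@@H](c1ccc(OC)cc1)[C@@H]3c1cc(OC)cc(OC)c1)[C@H](c1ccc(OC)cc1)O2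
F7 | step 3 | 4-bromo-2-methoxy-6-[(4-methoxybenzyl)oxy]benzaldehyde | O=Cc1c(OCc2ccc(OC)cc2)cc(Br)cc1OC
F8 | step 3 | [4-bromo-2-methoxy-6-[(4-methoxybenzyl)oxy]phenyl](3,5-dimethoxyphenyl)methanol (racemic) | OC(c1c(OCc2ccc(OC)cc2)cc(Br)cc1OC)c1cc(OC)cc(OC)c1
F9 | step 3 | [4-bromo-2-methoxy-6-[(4-methoxybenzyl)oxy]phenyl](3,5-dimethoxyphenyl)methanone | O=C(c1c(OCc2ccc(OC)cc2)cc(Br)cc1OC)c1cc(OC)cc(OC)c1
F10 | step 3 | hydrazone of F9 | NN=C(c1c(OCc2ccc(OC)cc2)cc(Br)cc1OC)c1cc(OC)cc(OC)c1
F11 | step 3 | diaryldiazomethane from F10 | [N-]=[N+]=C(c1c(OCc2ccc(OC)cc2)cc(Br)cc1OC)c1cc(OC)cc(OC)c1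
F12 | step 3 | (2S,3R)-6-bromo-3-(3,5-dimethoxyphenyl)-4-methoxy-2-(4-methoxyphenyl)-2,3-dihydro-1-benzofuran (2,3-cis) | Brc1cc(OC)c2c(c1)O[C@H](c1ccc(OC)cc1)[C@@H]2c1cc(OC)cc(OC)c1
F13 | step 8 | (2S,3S)-2-(4-acetoxyphenyl)-3-[(2R,3R)-4-acetoxy-2-(4-acetoxyphenyl)-3-(3,5-diacetoxyphenyl)-2,3-dihydro-1-benzofuran-6-yl]-4-ethenyl-2,3-dihydro-1-benzofuran-6-yl acetate | C=Cc1cc(OC(C)=O)cc2c1[C@H](c1cc(OC(C)=O)c3c(c1)O[C@@H](c1ccc(OC(C)=O)cc1)[C@@H]3c1cc(OC(C)=O)cc(OC(C)=O)c1)[C@@H](c1ccc(OC(C)=O)cc1)O2
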